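**Strategy.** The synthesis rests on cutting the O1–C8a bond of ring C. Because C8a lies ortho to the C4 carbonyl on ring A, a fluoride placed there is an activated leaving group, and the ring-B-side enolate oxygen of a 2-benzyloxy-1,3-diketone can displace it intramolecularly. One base-mediated SNAr therefore forges the aryl ether bond, closes the pyranone and delivers the fully oxygenated flavonol core with the C3 oxygen already in place. The precursor is a 1-(2-fluoroaryl)-3-aryl-2-(benzyloxy)propane-1,3-dione assembled from a fluorinated ring A ketone and a ring B acid chloride. All four free hydroxyls are masked as benzyl ethers, so a single hydrogenolysis finishes the route.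

Key step: step 10

Remarks on the chemistry:
- Ring positions are quoted with flavone numbering (O1, C2, C3, C4, C4a, C5–C8, C8a).
- Assumption: in fluoroarene 5 the ring hydrogen flanked by F and OBn is the kinetically most acidic one.
- Diketone 16 is drawn in its keto form; it is racemic at the central carbon, enolises freely, and that centre disappears in step 10.
- Benzyloxyacetyl chloride is taken as the purchasable activated form of benzyloxyacetic acid.

**Route**

Step 1
Reactants: 1 3-fluoro-4-hydroxy-5-methoxybenzaldehyde
Product: 2 3-fluoro-4,5-dimethoxybenzaldehyde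
Conditions: MeI, K2CO3, DMF, rt
Reagents that add atoms: iodomethane, CI
Why: Williamson O-methylation of the acidic phenol flanked by F and OMe; the aldehyde is inert to carbonate and iodomethane.

Step 2
Reactants: 2 3-fluoro-4,5-dimethoxybenzaldehyde
Product: 4 3-fluoro-4,5-dimethoxyphenol, via 3-fluoro-4,5-dimethoxyphenyl formate 3 (not isolated)
Conditions: mCPBA, CH2Cl2, 0 °C to rt; aq. NaHCO3 wash; then K2CO3 (cat.), MeOH, rt
Reagents that add atoms: 3-chloroperoxybenzoic acid (mCPBA), OOC(=O)c1cccc(Cl)c1
Why: Baeyer–Villiger (Dakin-type) oxidation in which the electron-rich aryl group migrates in preference to hydride to give the aryl formate, which mild base-catalysed methanolysis cleaves to the phenol.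

Step 3
Reactants: 4 3-fluoro-4,5-dimethoxyphenol
Product: 5 5-(benzyloxy)-1-fluoro-2,3-dimethoxybenzene
Conditions: BnBr, K2CO3, DMF, rt
Reagents that add atoms: benzyl bromide, BrCc1ccccc1
Why: Williamson benzylation of the only free hydroxyl, giving an ether that survives organolithium and carbonate conditions and leaves later by hydrogenolysis.

Step 4
Reactants: 6 benzyloxyacetyl chloride
Product: 7 2-(benzyloxy)-N-methoxy-N-methylacetamide
Conditions: MeNH(OMe)·HCl, Et3N, CH2Cl2, 0 °C to rt
Reagents that add atoms: N,O-dimethylhydroxylamine hydrochloride, CNOC.Cl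
Why: N-acylation of the hydroxylamine by the acid chloride (Weinreb amide formation), a fast and selective amide-forming reaction.

Step 5
Reactants: 5 5-(benzyloxy)-1-fluoro-2,3-dimethoxybenzene; 7 2-(benzyloxy)-N-methoxy-N-methylacetamide
Product: 10 2-(benzyloxy)-1-[6-(benzyloxy)-2-fluoro-3,4-dimethoxyphenyl]ethan-1-one, via aryllithium 8 (not isolated), via lithium hemiaminal adduct 9 (not isolated)
Conditions: n-BuLi, THF, −78 °C; then 7, −78 °C; aq. NH4Cl
Reagents that add atoms: none
Why: Directed ortho-metalation followed by Weinreb ketone synthesis: fluorine acidifies its ortho hydrogen more strongly than methoxy does, so n-BuLi at −78 °C should remove the hydrogen between F and OBn, and the chelated tetrahedral adduct with the amide resists a second addition and releases the ketone only on aqueous quench.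

Step 6
Reactants: 11 methyl 3,5-dihydroxy-4-methoxybenzoate
Product: 12 methyl 3,5-bis(benzyloxy)-4-methoxybenzoate
Conditions: BnBr, K2CO3, DMF, 60 °C
Reagents that add atoms: benzyl bromide, BrCc1ccccc1
Why: Twofold Williamson benzylation of the two equivalent phenols; the methyl ester is untouched by carbonate in DMF.

Step 7
Reactants: 12 methyl 3,5-bis(benzyloxy)-4-methoxybenzoate
Product: 13 3,5-bis(benzyloxy)-4-methoxybenzoic acid
Conditions: NaOH, THF/MeOH/H2O, 60 °C; then aq. HCl
Reagents that add atoms: sodium hydroxide, [Na+].[OH-]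
Why: Saponification (acyl–oxygen ester hydrolysis) followed by acidification; the aryl benzyl and methyl ethers are stable to aqueous base.

Step 8
Reactants: 13 3,5-bis(benzyloxy)-4-methoxybenzoic acid
Product: 14 3,5-bis(benzyloxy)-4-methoxybenzoyl chloride
Conditions: (COCl)2, DMF (cat.), CH2Cl2, 0 °C to rt
Reagents that add atoms: oxalyl chloride, O=C(Cl)C(=O)Cl
Why: Acid chloride formation through the chloroiminium species generated from DMF, with only gaseous co-products, so the crude chloride can be used after evaporation.

Step 9
Reactants: 10 2-(benzyloxy)-1-[6-(benzyloxy)-2-fluoro-3,4-dimethoxyphenyl]ethan-1-one; 14 3,5-bis(benzyloxy)-4-methoxybenzoyl chloride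
Product: 16 2-(benzyloxy)-1-[6-(benzyloxy)-2-fluoro-3,4-dimethoxyphenyl]-3-[3,5-bis(benzyloxy)-4-methoxyphenyl]propane-1,3-dione, via lithium enolate 15 (not isolated)
Conditions: LiN(SiMe3)2 (2.2 equiv), THF, −78 °C; then 14, −78 to 0 °C; aq. NH4Cl
Reagents that add atoms: none
Why: Claisen-type C-acylation of a preformed, chelated lithium enolate by an aroyl chloride; the second equivalent of base converts the more acidic diketone into its enolate as it forms, which suppresses proton exchange and further acylation.

Step 10
Reactants: 16 2-(benzyloxy)-1-[6-(benzyloxy)-2-fluoro-3,4-dimethoxyphenyl]-3-[3,5-bis(benzyloxy)-4-methoxyphenyl]propane-1,3-dione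
Product: 18 3,5-bis(benzyloxy)-2-[3,5-bis(benzyloxy)-4-methoxyphenyl]-7,8-dimethoxy-4H-chromen-4-one, via potassium enolate 17 (not isolated)
Conditions: K2CO3, DMF, 80 °C
Reagents that add atoms: none
Why: Carbonate removes the acidic hydrogen between the two carbonyl groups, and the enolate oxygen on the ring B side adds to C8a to give a Meisenheimer-type σ-adduct whose charge is absorbed through C4a by the ortho C4 carbonyl; loss of fluoride then restores ring A and leaves the O1–C8a bond. The closest known reaction type is the base-mediated intramolecular SNAr O-arylation of 1-(2-fluoroaryl)-1,3-diketones to 4H-chromen-4-ones. Ring C closes as a six-membered ring by addition–elimination at an sp2 carbon, formally a 6-endo-trig conjugate addition to the C8a=C4a–C4=O unit followed by β-elimination of fluoride; attack through the other oxygen or the central carbon would need a four-membered ring and is excluded. No stereocenter is created, and the labile centre of 16 vanishes as C3 becomes sp2. The selectivity needed is displacement at C8a alone: fluoride is the only good leaving group ortho to the ketone and within six-membered reach of the nucleophilic oxygen, and the benzyloxy group at the other ortho position is a far poorer nucleofuge. The alkoxy groups at C5 and C7 stand meta to the reacting carbon, so their lone pairs cannot feed electron density into C8a.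

Step 11
Reactants: 18 3,5-bis(benzyloxy)-2-[3,5-bis(benzyloxy)-4-methoxyphenyl]-7,8-dimethoxy-4H-chromen-4-one
Product: 19 3,5-dihydroxy-2-(3,5-dihydroxy-4-methoxyphenyl)-7,8-dimethoxy-4H-chromen-4-one
Conditions: H2 (1 atm), 10% Pd/C, THF/MeOH, rt
Reagents that add atoms: none
Why: Catalytic hydrogenolysis cleaves the three aryl benzyl ethers and the C3 enol benzyl ether at their benzylic C–O bonds, while the chromen-4-one, the methyl ethers and the aromatic rings are not reduced under one atmosphere of hydrogen at room temperature.

**Compound list**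

1 | 3-fluoro-4-hydroxy-5-methoxybenzaldehyde | COc1cc(C=O)cc(F)c1O | starting material
2 | 3-fluoro-4,5-dimethoxybenzaldehyde | COc1cc(C=O)cc(F)c1OC | intermediate
3 | 3-fluoro-4,5-dimethoxyphenyl formate | COc1cc(OC=O)cc(F)c1OC | intermediate
4 | 3-fluoro-4,5-dimethoxyphenol | COc1cc(O)cc(F)c1OC | intermediate
5 | 5-(benzyloxy)-1-fluoro-2,3-dimethoxybenzene | COc1cc(OCc2ccccc2)cc(F)c1OC | intermediate
6 | benzyloxyacetyl chloride | O=C(Cl)COCc1ccccc1 | starting material
7 | 2-(benzyloxy)-N-methoxy-N-methylacetamide | CON(C)C(=O)COCc1ccccc1 | intermediate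
8 | [6-(benzyloxy)-2-fluoro-3,4-dimethoxyphenyl]lithium | [Li]c1c(F)c(OC)c(OC)cc1OCc1ccccc1 | intermediate
9 | lithium 2-(benzyloxy)-1-[6-(benzyloxy)-2-fluoro-3,4-dimethoxyphenyl]-1-[methoxy(methyl)amino]ethan-1-olate (racemic) | [Li]OC(COCc1ccccc1)(N(C)OC)c1c(F)c(OC)c(OC)cc1OCc1ccccc1 | intermediate
10 | 2-(benzyloxy)-1-[6-(benzyloxy)-2-fluoro-3,4-dimethoxyphenyl]ethan-1-one | COc1cc(OCc2ccccc2)c(C(=O)COCc2ccccc2)c(F)c1OC | intermediate
11 | methyl 3,5-dihydroxy-4-methoxybenzoate | COC(=O)c1cc(O)c(OC)c(O)c1 | starting material
12 | methyl 3,5-bis(benzyloxy)-4-methoxybenzoate | COC(=O)c1cc(OCc2ccccc2)c(OC)c(OCc2ccccc2)c1 | intermediate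
13 | 3,5-bis(benzyloxy)-4-methoxybenzoic acid | OC(=O)c1cc(OCc2ccccc2)c(OC)c(OCc2ccccc2)c1 | intermediate
14 | 3,5-bis(benzyloxy)-4-methoxybenzoyl chloride | O=C(Cl)c1cc(OCc2ccccc2)c(OC)c(OCc2ccccc2)c1 | intermediate
15 | lithium (Z)-2-(benzyloxy)-1-[6-(benzyloxy)-2-fluoro-3,4-dimethoxyphenyl]ethen-1-olate | [Li]O/C(=C\OCc1ccccc1)c1c(F)c(OC)c(OC)cc1OCc1ccccc1 | intermediate
16 | 2-(benzyloxy)-1-[6-(benzyloxy)-2-fluoro-3,4-dimethoxyphenyl]-3-[3,5-bis(benzyloxy)-4-methoxyphenyl]propane-1,3-dione (racemic, enolisable) | COc1cc(OCc2ccccc2)c(C(=O)C(OCc2ccccc2)C(=O)c2cc(OCc3ccccc3)c(OC)c(OCc3ccccc3)c2)c(F)c1OC | intermediate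
17 | potassium (E)-2-(benzyloxy)-3-[6-(benzyloxy)-2-fluoro-3,4-dimethoxyphenyl]-1-[3,5-bis(benzyloxy)-4-methoxyphenyl]-3-oxoprop-1-en-1-olate (drawn in the geometry that cyclises) | [K]O/C(=C(/OCc1ccccc1)C(=O)c1c(F)c(OC)c(OC)cc1OCc1ccccc1)c1cc(OCc2ccccc2)c(OC)c(OCc2ccccc2)c1 | intermediate
18 | 3,5-bis(benzyloxy)-2-[3,5-bis(benzyloxy)-4-methoxyphenyl]-7,8-dimethoxy-4H-chromen-4-one | COc1cc(OCc2ccccc2)c2c(=O)c(OCc3ccccc3)c(-c3cc(OCc4ccccc4)c(OC)c(OCc4ccccc4)c3)oc2c1OC | intermediate
19 | 3,5-dihydroxy-2-(3,5-dihydroxy-4-methoxyphenyl)-7,8-dimethoxy-4H-chromen-4-one | COc1cc(O)c2c(=O)c(O)c(-c3cc(O)c(OC)c(O)c3)oc2c1OC | target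

**Step count**

Total steps: 11.
Longest linear sequence: 7 steps (steps 1, 2, 3, 5, 9, 10, 11, from compound 1).

**Steps most likely to fail**

Step 5. The base may remove the ring hydrogen flanked by the methoxy and benzyloxy groups instead of the one next to fluorine. The aryllithium may also lose LiF to an aryne if it warms, and the benzylic position of the ether may be metalated. The fallback fixes the site by electrophilic substitution instead of by acidity. It sets out from 5, which is brominated with NBS in MeCN at 0 °C; attack is expected para to the C3 methoxy group, giving 1-(benzyloxy)-2-bromo-3-fluoro-4,5-dimethoxybenzene F1, and any regioisomer can be removed and the structure confirmed at this stage. Bromine–lithium exchange of F1 with n-BuLi in THF at −78 °C then generates aryllithium 8 without any deprotonation, and the route is rejoined at 8, which is treated with 7 as in step 5 to give 10.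

Step 9. The enolate may react at oxygen to give an enol ester, or proton transfer and double acylation may erode the diketone. The fallback replaces acylation by aldol addition and oxidation. It sets out from 10 and 12. Ester 12 is reduced with LiAlH4 in THF at 0 °C to [3,5-bis(benzyloxy)-4-methoxyphenyl]methanol F2, which MnO2 in CH2Cl2 oxidises to 3,5-bis(benzyloxy)-4-methoxybenzaldehyde F3. Lithium enolate 15, made from 10 as in step 9, is added to F3 at −78 °C to give 2-(benzyloxy)-1-[6-(benzyloxy)-2-fluoro-3,4-dimethoxyphenyl]-3-[3,5-bis(benzyloxy)-4-methoxyphenyl]-3-hydroxypropan-1-one F4 as a diastereomer mixture of no consequence. Dess–Martin periodinane in CH2Cl2 with NaHCO3 then oxidises the carbinol, and the route is rejoined at 16.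

Step 10. Fluoride displacement may be slow on the electron-rich ring A, whose ketone is twisted out of conjugation by its two ortho substituents, and retro-Claisen cleavage of the diketone by carbonate and adventitious water may compete. The fallback closes ring C with a stronger oxygen nucleophile at the alcohol oxidation level and adjusts the oxidation state afterwards. It sets out from 10, which is converted into aldol adduct F4 as described for step 9. Treatment of F4 with NaH in THF/DMF from 0 °C to rt forms the alkoxide, which should displace fluoride at C8a; retro-aldol cleavage is reversible whereas ring closure is not. This gives 3,5-bis(benzyloxy)-2-[3,5-bis(benzyloxy)-4-methoxyphenyl]-7,8-dimethoxy-2,3-dihydro-4H-chromen-4-one F5 as a diastereomer mixture. Dehydrogenation of F5 across C2–C3 with DDQ in 1,4-dioxane at reflux, a standard flavanone-to-flavone oxidation, returns the route at 18.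

**Further compounds**

F1 | step 5 | 1-(benzyloxy)-2-bromo-3-fluoro-4,5-dimethoxybenzene | COc1cc(OCc2ccccc2)c(Br)c(F)c1OC
F2 | step 9 | [3,5-bis(benzyloxy)-4-methoxyphenyl]methanol | OCc1cc(OCc2ccccc2)c(OC)c(OCc2ccccc2)c1
F3 | step 9 | 3,5-bis(benzyloxy)-4-methoxybenzaldehyde | O=Cc1cc(OCc2ccccc2)c(OC)c(OCc2ccccc2)c1
F4 | step 9 | 2-(benzyloxy)-1-[6-(benzyloxy)-2-fluoro-3,4-dimethoxyphenyl]-3-[3,5-bis(benzyloxy)-4-methoxyphenyl]-3-hydroxypropan-1-one (racemic diastereomer mixture) | COc1cc(OCc2ccccc2)c(C(=O)C(OCc2ccccc2)C(O)c2cc(OCc3ccccc3)c(OC)c(OCc3ccccc3)c2)c(F)c1OC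
F5 | step 10 | 3,5-bis(benzyloxy)-2-[3,5-bis(benzyloxy)-4-methoxyphenyl]-7,8-dimethoxy-2,3-dihydro-4H-chromen-4-one (racemic diastereomer mixture) | COc1cc(OCc2ccccc2)c2C(=O)C(OCc3ccccc3)C(c3cc(OCc4ccccc4)c(OC)c(OCc4ccccc4)c3)Oc2c1OC
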